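**Strategy.** Ring C of the flavonol is cut at O1–C2 and at the C3–O bond, which turns C2–C3–C4 into the enone bridge of a chalcone whose ring A already carries all five oxygens. In one flask the enone is epoxidised, the acetal on the C8a oxygen (the future O1) is removed and that oxygen attacks the p-anisyl-bearing carbon, so the C3 hydroxyl, the O1–C2 bond and ring C appear together. The feature exploited is the C2–C3–C4(=O) unit flanked by the C8a oxygen and by the cation-stabilising ring B at C2. The precursor is the (E)-chalcone with 2'-OMOM, 4'-OBn and 3',5',6'-OMe groups on ring A and a 4-methoxyphenyl ring B.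

Key step: step 8

Remark on the chemistry: the target has no stereocentre; compounds 11, 12 and 13 are racemic (one enantiomer drawn, trans relative configuration), and both stereocentres are removed in step 9.

**Step 1**
Reactants: 1 2,6-dimethoxyphenol
Product: 2 2-(benzyloxy)-1,3-dimethoxybenzene
Conditions: BnBr, K2CO3, DMF, 60 °C
Reagents that add atoms: benzyl bromide, BrCc1ccccc1
Why: Williamson etherification of the phenoxide with a benzylic bromide is fast and O-selective, and the benzyl ether should mask the future C7 oxygen through all later acidic, basic and oxidative steps until hydrogenolysis.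

**Step 2**
Reactants: 2 2-(benzyloxy)-1,3-dimethoxybenzene
Product: 3 3-(benzyloxy)-1,5-dibromo-2,4-dimethoxybenzene
Conditions: NBS (2.2 equiv), MeCN, rt to 50 °C
Reagents that add atoms: N-bromosuccinimide, O=C1CCC(=O)N1Br
Why: Electrophilic aromatic bromination should go para to each in-plane methoxy group (C4 and C6 of 2), because the twisted central benzyloxy group activates its own para position far less, as in the dibromination of 1,2,3-trimethoxybenzene.

**Step 3**
Reactants: 3 3-(benzyloxy)-1,5-dibromo-2,4-dimethoxybenzene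
Product: 4 5-(benzyloxy)-4,6-dimethoxybenzene-1,3-diol
Conditions: Pd2(dba)3 (cat.), tBuXPhos (cat.), KOH, 1,4-dioxane/H2O, 100 °C, degassed; then 1 M HCl
Reagents that add atoms: potassium hydroxide, [K+].[OH-]
Why: Palladium-catalysed C–O coupling of aryl bromides with hydroxide (oxidative addition to zerovalent palladium, bromide–hydroxide exchange, reductive elimination from the bulky biarylphosphine complex) is an established phenol synthesis that tolerates ortho-alkoxy groups and benzyl ethers, and the meta relationship of the two bromides keeps the second oxidative addition from being shut down by the first phenoxide.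

**Step 4**
Reactants: 4 5-(benzyloxy)-4,6-dimethoxybenzene-1,3-diol
Product: 6 1-[4-(benzyloxy)-2,6-dihydroxy-3,5-dimethoxyphenyl]ethan-1-one, via ketiminium chloride 5 (not isolated)
Conditions: MeCN, ZnCl2, HCl (g), Et2O, 0 °C; then H2O, 90 °C
Reagents that add atoms: acetonitrile, CC#N; water, O
Why: In this Hoesch reaction the nitrilium species from MeCN, HCl and ZnCl2 should attack the only free ring carbon, which is activated by two ortho hydroxyls and the para benzyloxy group, and the ketiminium salt 5 is then hydrolysed to the ketone under conditions too mild to cleave the benzyl ether.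

**Step 5**
Reactants: 6 1-[4-(benzyloxy)-2,6-dihydroxy-3,5-dimethoxyphenyl]ethan-1-one
Product: 7 1-[4-(benzyloxy)-2-hydroxy-3,5,6-trimethoxyphenyl]ethan-1-one
Conditions: MeI (1.05 equiv), K2CO3 (1.1 equiv), acetone, 40 °C
Reagents that add atoms: iodomethane, CI
Why: Williamson methylation with one equivalent of MeI should stop at the mono-ether, because the two hydroxyls of 6 are equivalent and the one left in 7 is locked in a hydrogen bond to the carbonyl and is far less nucleophilic (the classical selective mono-alkylation of 2,6-dihydroxyacetophenones).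

**Step 6**
Reactants: 7 1-[4-(benzyloxy)-2-hydroxy-3,5,6-trimethoxyphenyl]ethan-1-one
Product: 8 1-[4-(benzyloxy)-3,5,6-trimethoxy-2-(methoxymethoxy)phenyl]ethan-1-one
Conditions: NaH, DMF, 0 °C; then MOMCl, 0 °C to rt
Reagents that add atoms: chloromethyl methyl ether, COCCl
Why: Irreversible deprotonation by NaH breaks the chelate and the sodium phenoxide is O-alkylated by MOMCl (Williamson-type acetal formation), giving a base-stable, acid-labile mask for the oxygen that becomes O1.

**Step 7**
Reactants: 8 1-[4-(benzyloxy)-3,5,6-trimethoxy-2-(methoxymethoxy)phenyl]ethan-1-one; 9 4-methoxybenzaldehyde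
Product: 10 (E)-1-[4-(benzyloxy)-3,5,6-trimethoxy-2-(methoxymethoxy)phenyl]-3-(4-methoxyphenyl)prop-2-en-1-one
Conditions: KOH, EtOH/H2O, rt
Reagents that add atoms: none
Why: In this Claisen–Schmidt condensation the potassium enolate of the methyl ketone adds to the non-enolisable aldehyde and E1cB dehydration gives the thermodynamically favoured (E)-enone, the MOM and benzyl ethers being inert to hydroxide.

**Step 8**
Reactants: 10 (E)-1-[4-(benzyloxy)-3,5,6-trimethoxy-2-(methoxymethoxy)phenyl]-3-(4-methoxyphenyl)prop-2-en-1-one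
Product: 13 rac-(2R,3R)-7-(benzyloxy)-3-hydroxy-5,6,8-trimethoxy-2-(4-methoxyphenyl)chroman-4-one (trans-dihydroflavonol), via MOM-protected trans-epoxide 11 (not isolated), via free-phenol trans-epoxide 12 (not isolated)
Conditions: 30% aq. H2O2, 2 M NaOH, MeOH/THF, 0 °C to rt; aq. Na2SO3; then conc. HCl (to ca. 1 M), 55 °C
Reagents that add atoms: hydrogen peroxide, OO
Why: Hydroperoxide anion adds to the β-carbon of the enone and the resulting enolate displaces hydroxide (Weitz–Scheffer epoxidation) to give the trans-epoxide 11, whose oxygen becomes the C3 hydroxyl; after the residual peroxide is reduced with sulfite so that no chlorinating species can form, methanolic HCl transfers the MOM group to methanol and protonates the epoxide of phenol 12. The closest known reaction type is the epoxidation and acid-induced cyclisation of 2'-O-methoxymethyl chalcones to dihydroflavonols. Ring C closes by 6-endo-tet attack of the C8a hydroxyl on the benzylic epoxide carbon, forming O1–C2. C3 keeps the configuration it had in the trans-epoxide and C2 is set by inversion at the benzylic carbon, so the 2,3-trans isomer should form, and any ionisation at C2 would still settle on this diequatorial isomer. The step needs 6-endo closure rather than 5-exo attack at the α-carbon, methanol capture or a 1,2-acyl shift: the 4-methoxyphenyl group concentrates positive charge at C2 while the carbonyl disfavours substitution at C3, the phenol is held next to C2, and a benzylic methyl ether formed by methanolysis would re-ionise under the same acid and be drawn into the ring. Acid is chosen because a base-mediated closure with an alkoxy group at C5 is known to divert to aurones.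

**Step 9**
Reactants: 13 rac-(2R,3R)-7-(benzyloxy)-3-hydroxy-5,6,8-trimethoxy-2-(4-methoxyphenyl)chroman-4-one
Product: 14 7-(benzyloxy)-3-hydroxy-5,6,8-trimethoxy-2-(4-methoxyphenyl)-4H-chromen-4-one
Conditions: I2, KOAc, AcOH, reflux
Reagents that add atoms: none
Why: Enolisation, iodination at C3 and loss of HI give the 3,4-dione, which tautomerises to the aromatic 3-hydroxychromone (the known iodine–acetate dehydrogenation of dihydroflavonols), while acetate buffers the HI so that the ethers should survive.

**Step 10**
Reactants: 14 7-(benzyloxy)-3-hydroxy-5,6,8-trimethoxy-2-(4-methoxyphenyl)-4H-chromen-4-one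
Product: 15 7-(benzyloxy)-3,5,6,8-tetramethoxy-2-(4-methoxyphenyl)-4H-chromen-4-one
Conditions: MeI, K2CO3, acetone, reflux
Reagents that add atoms: iodomethane, CI
Why: Williamson methylation of the only free hydroxyl, the acidic C3 enol, should proceed cleanly under standard carbonate conditions.

**Step 11**
Reactants: 15 7-(benzyloxy)-3,5,6,8-tetramethoxy-2-(4-methoxyphenyl)-4H-chromen-4-one
Product: 16 7-hydroxy-3,5,6,8-tetramethoxy-2-(4-methoxyphenyl)-4H-chromen-4-one
Conditions: H2 (1 atm), 10% Pd/C, EtOAc/MeOH, rt
Reagents that add atoms: none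
Why: Catalytic hydrogenolysis cleaves the benzylic C–O bond selectively, since the tetrasubstituted conjugated C2=C3 bond of the 3-methoxyflavone and the aryl methyl ethers are not reduced under one atmosphere of hydrogen at room temperature.

**Compound list**
1 | 2,6-dimethoxyphenol | COc1cccc(OC)c1O | starting material
2 | 2-(benzyloxy)-1,3-dimethoxybenzene | COc1cccc(OC)c1OCc1ccccc1 | intermediate
3 | 3-(benzyloxy)-1,5-dibromo-2,4-dimethoxybenzene | COc1c(Br)cc(Br)c(OC)c1OCc1ccccc1 | intermediate
4 | 5-(benzyloxy)-4,6-dimethoxybenzene-1,3-diol | COc1c(O)cc(O)c(OC)c1OCc1ccccc1 | intermediate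
5 | 1-[4-(benzyloxy)-2,6-dihydroxy-3,5-dimethoxyphenyl]ethan-1-iminium chloride | CC(=[NH2+])c1c(O)c(OC)c(OCc2ccccc2)c(OC)c1O.[Cl-] | intermediate
6 | 1-[4-(benzyloxy)-2,6-dihydroxy-3,5-dimethoxyphenyl]ethan-1-one | CC(=O)c1c(O)c(OC)c(OCc2ccccc2)c(OC)c1O | intermediate
7 | 1-[4-(benzyloxy)-2-hydroxy-3,5,6-trimethoxyphenyl]ethan-1-one | CC(=O)c1c(O)c(OC)c(OCc2ccccc2)c(OC)c1OC | intermediate
8 | 1-[4-(benzyloxy)-3,5,6-trimethoxy-2-(methoxymethoxy)phenyl]ethan-1-one | COCOc1c(OC)c(OCc2ccccc2)c(OC)c(OC)c1C(C)=O | intermediate
9 | 4-methoxybenzaldehyde | COc1ccc(C=O)cc1 | starting material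
10 | (E)-1-[4-(benzyloxy)-3,5,6-trimethoxy-2-(methoxymethoxy)phenyl]-3-(4-methoxyphenyl)prop-2-en-1-one | COCOc1c(OC)c(OCc2ccccc2)c(OC)c(OC)c1C(=O)/C=C/c1ccc(OC)cc1 | intermediate
11 | rac-[4-(benzyloxy)-3,5,6-trimethoxy-2-(methoxymethoxy)phenyl][(2R,3S)-3-(4-methoxyphenyl)oxiran-2-yl]methanone (trans-epoxide) | COCOc1c(OC)c(OCc2ccccc2)c(OC)c(OC)c1C(=O)[C@@H]1O[C@H]1c1ccc(OC)cc1 | intermediate
12 | rac-[4-(benzyloxy)-2-hydroxy-3,5,6-trimethoxyphenyl][(2R,3S)-3-(4-methoxyphenyl)oxiran-2-yl]methanone (trans-epoxide) | Oc1c(OC)c(OCc2ccccc2)c(OC)c(OC)c1C(=O)[C@@H]1O[C@H]1c1ccc(OC)cc1 | intermediate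
13 | rac-(2R,3R)-7-(benzyloxy)-3-hydroxy-5,6,8-trimethoxy-2-(4-methoxyphenyl)chroman-4-one (trans) | COc1ccc([C@@H]2[C@H](C(=O)c3c(OC)c(OC)c(OCc4ccccc4)c(OC)c3O2)O)cc1 | intermediate
14 | 7-(benzyloxy)-3-hydroxy-5,6,8-trimethoxy-2-(4-methoxyphenyl)-4H-chromen-4-one | COc1ccc(-c2oc3c(OC)c(OCc4ccccc4)c(OC)c(OC)c3c(=O)c2O)cc1 | intermediate
15 | 7-(benzyloxy)-3,5,6,8-tetramethoxy-2-(4-methoxyphenyl)-4H-chromen-4-one | COc1ccc(-c2oc3c(OC)c(OCc4ccccc4)c(OC)c(OC)c3c(=O)c2OC)cc1 | intermediate
16 | 7-hydroxy-3,5,6,8-tetramethoxy-2-(4-methoxyphenyl)-4H-chromen-4-one | COc1ccc(-c2oc3c(OC)c(O)c(OC)c(OC)c3c(=O)c2OC)cc1 | target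

**Totals.** Total step count: 11. Longest linear sequence: 11 steps (1 to 16); 4-methoxybenzaldehyde 9 enters at step 7.

**Steps most likely to fail**

Step 8. The epoxide next to the 4-methoxyphenyl ring may be opened by methanol, or may rearrange by a 1,2-acyl shift, before the acetal on the C8a oxygen has been cleaved, so that ring closure is incomplete or takes the 5-exo course. The fallback sets out from chalcone 10 and builds ring C before the C3 oxygen is introduced. Brief treatment with dilute HCl in MeOH/THF at room temperature should remove the MOM group and give (E)-1-[4-(benzyloxy)-2-hydroxy-3,5,6-trimethoxyphenyl]-3-(4-methoxyphenyl)prop-2-en-1-one F1. Oxidative cyclisation with catalytic I2 in DMSO at 120 °C should give the flavone 7-(benzyloxy)-5,6,8-trimethoxy-2-(4-methoxyphenyl)-4H-chromen-4-one F2. Epoxidation of the C2=C3 bond with dimethyldioxirane in acetone/CH2Cl2 at 0 °C should give the ring-fused epoxide rac-7-(benzyloxy)-2,3-epoxy-5,6,8-trimethoxy-2-(4-methoxyphenyl)chroman-4-one F3, and catalytic p-TsOH in CH2Cl2 should isomerise it to the flavonol. The fallback comes back to the route at 14, so step 9 is also bypassed.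

Step 3. The second C–O coupling may stall, with protodebromination or diaryl ether formation competing, and the electron-rich resorcinol dianion may be oxidised by traces of air at 100 °C. The fallback sets out from dibromide 3 and replaces direct hydroxylation by C–B bond formation and oxidation. Double Miyaura borylation (B2pin2, PdCl2(dppf), KOAc, 1,4-dioxane, 90 °C) should give 2,2'-[5-(benzyloxy)-4,6-dimethoxy-1,3-phenylene]bis(4,4,5,5-tetramethyl-1,3,2-dioxaborolane) F4. Oxidation with H2O2 and NaOH in THF at 0 °C, followed by mild acidification, should convert both C–B bonds into C–OH. The fallback comes back to the route at 4.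

Step 4. The benzyl ether may be lost under HCl and ZnCl2, or the nitrilium ion may be captured at a phenolic oxygen (imidate formation) instead of at carbon. The fallback sets out from diol 4 and installs the acetyl group by directed metalation instead of electrophilic substitution. MOMCl and i-Pr2NEt in CH2Cl2 should give 3-(benzyloxy)-2,4-dimethoxy-1,5-bis(methoxymethoxy)benzene F5. Lithiation between the two acetal oxygens with n-butyllithium in THF at 0 °C and trapping with N-methoxy-N-methylacetamide should give 1-[4-(benzyloxy)-3,5-dimethoxy-2,6-bis(methoxymethoxy)phenyl]ethan-1-one F6. HCl in MeOH at 40 °C should then remove both MOM groups. The fallback comes back to the route at 6.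

**Further compounds**
F1 | step 8 | (E)-1-[4-(benzyloxy)-2-hydroxy-3,5,6-trimethoxyphenyl]-3-(4-methoxyphenyl)prop-2-en-1-one | Oc1c(OC)c(OCc2ccccc2)c(OC)c(OC)c1C(=O)/C=C/c1ccc(OC)cc1
F2 | step 8 | 7-(benzyloxy)-5,6,8-trimethoxy-2-(4-methoxyphenyl)-4H-chromen-4-one | COc1ccc(-c2cc(=O)c3c(OC)c(OC)c(OCc4ccccc4)c(OC)c3o2)cc1
F3 | step 8 | rac-7-(benzyloxy)-2,3-epoxy-5,6,8-trimethoxy-2-(4-methoxyphenyl)chroman-4-one (cis ring fusion) | COc1ccc([C@]23O[C@H]2C(=O)c2c(OC)c(OC)c(OCc4ccccc4)c(OC)c2O3)cc1
F4 | step 3 | 2,2'-[5-(benzyloxy)-4,6-dimethoxy-1,3-phenylene]bis(4,4,5,5-tetramethyl-1,3,2-dioxaborolane) | COc1c(B2OC(C)(C)C(C)(C)O2)cc(B2OC(C)(C)C(C)(C)O2)c(OC)c1OCc1ccccc1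
F5 | step 4 | 3-(benzyloxy)-2,4-dimethoxy-1,5-bis(methoxymethoxy)benzene | COCOc1cc(OCOC)c(OC)c(OCc2ccccc2)c1OC
F6 | step 4 | 1-[4-(benzyloxy)-3,5-dimethoxy-2,6-bis(methoxymethoxy)phenyl]ethan-1-one | COCOc1c(OC)c(OCc2ccccc2)c(OC)c(OCOC)c1C(C)=O
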